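The constants describe a round with a leak. Free catalyst takes up substrate and becomes catalyst intermediate A. That takes up partner and becomes catalyst intermediate B, which reversibly gives back free catalyst and product. But two catalyst intermediate A can also meet, and then both become spent catalyst.

    substrate + free catalyst → catalyst intermediate A (k1 = 0.0171 L mol⁻¹ s⁻¹)
    partner + catalyst intermediate A → catalyst intermediate B (k2 = 0.00612 L mol⁻¹ s⁻¹)
    catalyst intermediate B ⇌ free catalyst + product (K3 = 0.173 M, k3 = 4.17 × 10⁻⁴ s⁻¹)
    2 catalyst intermediate A → spent catalyst (k4 = 0.0479 L mol⁻¹ s⁻¹)

substrate 0.20 M; partner 0.190 M; free catalyst 3.6 mM

- a species is counted by the substrate in it: one spent catalyst counts as two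
- for a step with 2 of a species take k times the square, and two of it per event
- a form made of two catalysts counts as two
- charge of substrate (flask): 0.20 M

1. the form that holds most of the catalyst when 50% of the substrate are converted (free catalyst / catalyst intermediate B / spent catalyst / catalyst intermediate A)
2. its share of the catalyst then
3. apparent order in free catalyst when 50% of the substrate are converted (percent change of the rate of making product for one percent more free catalyst charged)
4. factor on the rate of making product when 50% of the substrate are converted if partner is charged twice over

I follow one catalyst round this flask. Its wait in a form is one over its rate of moving on. At the charge it waits 0.0812 h as free catalyst, 0.239 h as catalyst intermediate A and 0.666 h as catalyst intermediate B. That last wait is the longest, so at the charge catalyst intermediate B is the resting state of the working round. I take each working form to hold a share equal to its wait over the wait of the whole round.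

The fork stands at catalyst intermediate A. Per uptake of partner the round makes one product, and per meeting two catalysts go. Dividing these rates, the catalyst lost per product grows with c(catalyst intermediate A), which I take as a fixed share of the working catalyst at given c(substrate) and c(partner). So in my reckoning working catalyst falls exponentially with product made. I call the exponent per mol/L of product the toll: two times the death constant, times the squared wait at catalyst intermediate A, over the wait of the round. At the charge it is 20.0 L mol⁻¹. At the midpoint of the way to 50% conversion, c(substrate) is 0.150 M and c(partner) is 0.140 M. The toll there is 33.0 L mol⁻¹, larger than at the charge, and I take it as the mean toll.

By my reckoning, about 0.100 M of product then leaves 3.69% of the catalyst working. With c(substrate) at 0.100 M, c(partner) at 0.0900 M and a round of 1.33 h, the largest form is spent catalyst, with 96.3%.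

Each dead catalyst also carried off a substrate. More catalyst therefore means less product at equal conversion, and less toll paid at the final 65.8 L mol⁻¹. So I reckon the order at 1.24.

With partner charged twice over, I reckon a midpoint toll of 7.15 L mol⁻¹, less than before, and a round at 50% conversion of 0.991 h. Survival and round together give a factor of 17.8.

The forecast gives spent catalyst at 96%, order 1.2 and factor 17, and holds that “this survival rather than the direct rate effect gives the large factor”. This flask gives spent catalyst at 96.2%, order 1.2 and factor 17.0, with 50% conversion reached after 8.53 d.

The death of catalyst intermediate A is the largest single effect on the rate in this flask at 50% conversion. The same run without that step has 26.1 times the actual rate there, and the mean toll I reckoned corresponds to a factor of 27.1. Without that step the order in free catalyst goes from 1.2 to 1.0.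

The rate constants were chosen freely; the flask was simulated.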